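**Remark on the chemistry:** flavone numbering (O1, C2 to C4, C4a, C5 to C8, C8a, primed locants for ring B) is used also for the open-chain precursors, and the 1,3-diketones are drawn in the diketo form although they should exist largely as enols.

## Structural features

The target is a flavone in which benzene ring A is fused along C4a–C8a to the 4-pyranone ring C (O1, C2, C3, C4) and the 2,5-dimethoxyphenyl ring B hangs on C2 through the C2–C1' bond; it has no stereocenter, so the problem is one of regiochemistry and oxidation level. Ring A is substituted everywhere except C6: a hydroxyl on C5 that is hydrogen bonded to the C4 carbonyl, methyl ethers on C7 and C8, and the ring oxygen O1 on C8a. The fragile groups are ring B, a hydroquinone dimethyl ether that strong one-electron oxidants such as (NH4)2Ce(NO3)6 would turn into a quinone, the pyranone, which hot aqueous base opens, the 5-hydroxyflavone unit, which strong acid can isomerise between the 5,7,8 and the 5,6,7 oxygenation pattern (Wessely–Moser rearrangement), and every hydroquinone intermediate, which air oxidises under base. The real difficulty lies in ring A: an acetophenone-type precursor carries oxygen on both carbons ortho to the acyl group, closure of ring C through the wrong one gives the 5,6,7-oxygenated isomer, and three neighbouring oxygens must end as one free hydroxyl (C5) and two methyl ethers (C7 and C8). The feature that the key step exploits is the para relation of the oxygens on C5 and C8, which lets ring A be raised to a 1,4-benzoquinone with carbonyls on C5 and C8. In that quinone the methoxy-bearing C8a is the β-carbon of the enone units C8a=C4a–C5=O and C8a=C4a–C4=O, so it accepts the side-chain enol oxygen by addition–elimination, while the C5 oxygen is a carbonyl and cannot close the ring. The same para relation serves the end game, because reduction returns a 5,8-diol in which only the C8 hydroxyl is free of the hydrogen bond to the C4 carbonyl.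

## Logic of the disconnections

**12 to 11.** The O–CH3 bond on C8 of 12 is cut. The two hydroxyls of 11 differ in kind: the one on C5 is held in a hydrogen bond to the C4 carbonyl, the one on C8 is an ordinary phenol. The gain is that C5 and C8 now carry the same function, which points to the quinone oxidation level. The forward step must deliver one methyl group with a weak base, close to one equivalent of electrophile, and without air.

**11 to 10.** No skeletal bond is cut; the two O–H bonds on C5 and C8 are removed, which takes ring A to the quinone. The reason is that 10 is the form in which ring C can be closed on C8a. The forward step needs a mild two-electron reductant that leaves C2=C3, C4=O and the C7 methyl ether alone.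

**10 to 8 through 9.** The O1–C8a bond of 10 is cut and a methoxy group is put back on C8a, which gives 9 and, two hydrogens lower, 8. Cutting here turns the regiochemical problem into one of oxidation level: in 9 the C5 oxygen is a carbonyl and C8a is the only electrophilic carbon with a leaving group within reach of the enol oxygen. The gain is an open-chain 1,3-diketone on a ring A of symmetrical origin. Compound 8 is kept as a free hydroquinone so that a mild oxidant which spares ring B can be used, since an oxidative demethylation of a fully methylated precursor could not tell ring A from ring B, and it is used as soon as it is made. The forward step demands that the intramolecular closure outruns intermolecular additions to the electron-poor quinone.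

**8 to 7.** The two O–benzyl bonds of 7 are cut. Benzyl is chosen because it is removed without acid or base, so the C5 hydroxyl of 8 cannot dehydrate onto the side chain and the hydroquinone is exposed only at the last moment. The forward step must leave the enolised diketone and the aryl ketone unreduced.

**7 to 5 and 6.** The C2–C3 bond is cut, between the central methylene and the carbonyl carbon that carries ring B. This is the convergent point: ring A arrives as the methyl ketone 5 and ring B as the ester 6. The forward step is a crossed Claisen condensation in which only 5 can enolise and only 6 can acylate; it needs at least two equivalents of base because the product is deprotonated.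

**5 to 4.** The two O–benzyl bonds are cut. Masking both hydroxyls of 4 stops the hydroquinone from being oxidised under the basic conditions that follow and keeps the phenoxides out of the condensation. The forward step must alkylate a chelated hydroxyl and a doubly flanked one.

**4 to 2 through 3.** The aryl–acetyl bond C4a–C4 is cut. In 2 the two free ring positions are equivalent by symmetry, so C-acylation can give only one ketone, and it places the acyl group between a hydroxyl (future C5) and a methoxy group (future leaving group on C8a). The forward step must acylate on carbon in the presence of free hydroxyls without cleaving a methyl ether.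

**2 to 1.** No skeletal bond is cut; 2 is the reduced form of 1, which is a stable commercial solid. Compound 2 is made fresh because it oxidises in air.

## Other disconnections considered

Alternative 1: The cut runs through C3–C4 and O1–C2, so ring C would be assembled from the salicyl alcohol 2-(hydroxymethyl)-3,5,6-trimethoxyphenol A1 and the alkyne 2-ethynyl-1,4-dimethoxybenzene A2. In the forward step catalytic FeCl3 would ionise A1 to the ortho-quinone methide derived from it, which would add A2 in a polar hetero-Diels–Alder reaction and give 2-(2,5-dimethoxyphenyl)-5,7,8-trimethoxy-4H-chromene A3.
- In its favour: two bonds and ring C are formed in one catalytic, convergent step. O1 is the phenol oxygen of A1 from the outset, so closure through a wrong oxygen cannot occur; on this point it is the equal of the chosen plan. On precedent for the key step it is the better, since this cycloaddition type is established and the chosen closure is not.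
- Against it here: A1 is a primary benzylic alcohol, so the quinone methide has no stabilising substituent on C4 and must compete with Friedel–Crafts benzylation of the electron-rich arenes. A3 is two oxidation levels short at C4, and oxidising a methylene next to an enol ether in the presence of ring B is delicate. The C5 methyl ether must then be cleaved selectively. A1 is not a stock compound, so the ring A regiochemistry problem is only moved into its preparation.
- Comparison: structurally both plans fix O1 unambiguously. Mechanistically the alternative is safer at the ring closure but riskier afterwards, because it ends with an oxidation of A3 while the chosen plan ends with a reduction and a methylation. In step economy the two should be close once A1 and A2 are made, so no clear gain is expected.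

Alternative 2: The cut is C7–C8, so ring A would be built last on a finished pyranone, methyl 3-[6-(2,5-dimethoxyphenyl)-2-(methoxymethyl)-4-oxo-4H-pyran-3-yl]-3-oxopropanoate A4. In the forward step excess LiN(iPr)2 would turn A4 into a dianion whose methoxymethyl carbanion (C8) attacks the ester carbon (C7); enolisation would then give 2-(2,5-dimethoxyphenyl)-5,7-dihydroxy-8-methoxy-4H-chromen-4-one A5. One methylation of the C7 hydroxyl of A5 would finish the synthesis.
- In its favour: it mirrors polyketide folding. The C8 methoxy group is carried in on its own carbon, so no 5,7,8 against 5,6,7 ambiguity exists; this is equal to the chosen plan. No hydroquinone or quinone is handled and ring B never meets an oxidant; here the alternative is the better. The final methylation of A5 at its most acidic hydroxyl, on C7, is at least as reliable as the C8 methylation of the chosen plan.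
- Against it here: A4 is a fully substituted pyranone that would itself need a long synthesis. The first deprotonation turns the ketoester into an enolate, which deactivates the ester toward attack. The carbanion on C8 is α-alkoxy and only vinylogously stabilised. LiN(iPr)2 may instead add to the pyranone or deprotonate C3.
- Comparison: structurally sound, mechanistically a known reaction type but on a demanding substrate, and clearly worse in step economy than the chosen plan.

Alternative 3: The cut is C4–C4a. 2,3,5-Trimethoxyphenol A6 would add to methyl 3-(2,5-dimethoxyphenyl)prop-2-ynoate A7, and hydrolysis would give (Z)-3-(2,5-dimethoxyphenyl)-3-(2,3,5-trimethoxyphenoxy)prop-2-enoic acid A8. In the forward key step P2O5 in CH3SO3H would activate the acid group of A8, which then acylates the only free position ortho to the aryloxy oxygen and gives 2-(2,5-dimethoxyphenyl)-5,7,8-trimethoxy-4H-chromen-4-one A9. Cleavage of the C5 methyl ether of A9, next to the carbonyl, would then give 12.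
- In its favour: every step is of a known type. The aryloxy ring of A8 has a single free ortho position, so regiochemistry is fixed; this is equal to the chosen plan. No redox change is needed. With A6 and A7 in hand only four operations are required, which is better than the chosen plan in step economy.
- Against it here: the medium is strongly acidic and both arenes of A8 are very electron-rich, so acylation of ring B from the E isomer (five-membered closure), sulfonylation and ether cleavage can compete. A6 and A7 are not common stock compounds. The last step must single out one of the five methyl ethers of A9, although the position next to the carbonyl is the one normally cleaved.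
- Comparison: on precedent and length the alternative is the better. The chosen plan avoids strong acid, delivers the free C5 hydroxyl without any demethylation and starts from two stock compounds, but rests on an untested ring closure.

Key step: step 6

## Route

Step 1
Reactants: 1 2,6-dimethoxy-1,4-benzoquinone
Product: 2 2,6-dimethoxybenzene-1,4-diol
Conditions: Na2S2O4, EtOAc/H2O, rt, N2
Reagents that add atoms: none
Why: Dithionite reduction of a p-quinone to its hydroquinone is fast in a two-phase system; 2 is air-sensitive and should be taken on at once.

Step 2
Reactants: 2 2,6-dimethoxybenzene-1,4-diol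
Product: 4 1-(3,6-dihydroxy-2,4-dimethoxyphenyl)ethanone, via difluoroboron chelate 3 (not isolated)
Conditions: BF3·OEt2, AcOH, 90 °C; then aq NaOAc
Reagents that add atoms: acetic acid, CC(=O)O
Why: BF3-mediated Friedel–Crafts C-acetylation of an electron-rich phenol; the two free ring positions of 2 are equivalent by symmetry, so only one ketone can form, and it is held as the deactivated chelate 3 until aqueous NaOAc hydrolyses it.

Step 3
Reactants: 4 1-(3,6-dihydroxy-2,4-dimethoxyphenyl)ethanone
Product: 5 1-[3,6-bis(benzyloxy)-2,4-dimethoxyphenyl]ethanone
Conditions: BnBr (2.5 equiv), K2CO3, DMF, 60 °C, Ar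
Reagents that add atoms: benzyl bromide, BrCc1ccccc1
Why: Williamson ether synthesis; warm DMF is needed to alkylate the chelated hydroxyl ortho to the acetyl group and the hydroxyl between two methoxy groups, and argon keeps the hydroquinone from being oxidised under base.

Step 4
Reactants: 5 1-[3,6-bis(benzyloxy)-2,4-dimethoxyphenyl]ethanone; 6 methyl 2,5-dimethoxybenzoate
Product: 7 1-[3,6-bis(benzyloxy)-2,4-dimethoxyphenyl]-3-(2,5-dimethoxyphenyl)propane-1,3-dione
Conditions: NaH, THF, 65 °C; then aq HCl
Reagents that add atoms: none
Why: Crossed Claisen condensation in which 5 is the only enolisable partner and 6 the only acylating one; deprotonation of the product diketone drives the equilibrium, and benzyl and methyl ethers are inert to NaH.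

Step 5
Reactants: 7 1-[3,6-bis(benzyloxy)-2,4-dimethoxyphenyl]-3-(2,5-dimethoxyphenyl)propane-1,3-dione
Product: 8 1-(3,6-dihydroxy-2,4-dimethoxyphenyl)-3-(2,5-dimethoxyphenyl)propane-1,3-dione
Conditions: H2 (1 atm), Pd/C, EtOAc, rt; filtered under Ar
Reagents that add atoms: none
Why: Hydrogenolysis of aryl benzyl ethers over Pd/C under neutral conditions; with no acid present the freed C5 hydroxyl can at most form a reversible hemiketal and should not dehydrate to the 5,6,7-oxygenated flavone, and 8 is used directly.

Step 6
Reactants: 8 1-(3,6-dihydroxy-2,4-dimethoxyphenyl)-3-(2,5-dimethoxyphenyl)propane-1,3-dione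
Product: 10 2-(2,5-dimethoxyphenyl)-7-methoxy-4H-chromene-4,5,8-trione, via acylquinone 9 (not isolated)
Conditions: Ag2O, 4 Å molecular sieves, CH2Cl2 (0.01 M), rt, dark
Reagents that add atoms: none
Why: Proposed new method: Ag2O should dehydrogenate hydroquinone 8 to acylquinone 9, as it does with simple acylhydroquinones, without touching the hydroquinone dimethyl ether of ring B; in 9 the methoxy-bearing C8a is the β-carbon of the two enone units C8a=C4a–C5=O and C8a=C4a–C4=O and hence a doubly activated vinylogous ester carbon. The Z-enol of the side chain, after rotation about C3–C4, can place its oxygen over C8a and add there in a conjugate fashion (from the other enol tautomer the same bond can be described as an oxa-6π electrocyclisation), and the resulting enolate, delocalised over the C4 and C5 oxygens, should re-form C4a=C8a by expelling methoxide, which ends as methanol. The closest known reaction type is the addition–elimination of amines, alkoxides and hydroxide at the methoxy-bearing carbon of methoxy-1,4-benzoquinones; an intramolecular version with a diketone enol oxygen that closes a pyranone is not known. Ring C is the only ring closed, by a 6-endo-trig attack on C8a, and no stereocenter is formed. The selectivity needed is closure on C8a instead of closure through the C5 oxygen, which would give the 5,6,7-oxygenated isomer. It is secured by the oxidation level: the C5 oxygen is a quinone carbonyl, 1,2-addition of the enol oxygen to that carbonyl is reversible and offers no leaving group, and C6 and the C7 methoxy carbon are out of reach of the tether. High dilution and molecular sieves are meant to hold back intermolecular Michael addition at C6 and attack by the liberated methanol.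

Step 7
Reactants: 10 2-(2,5-dimethoxyphenyl)-7-methoxy-4H-chromene-4,5,8-trione
Product: 11 2-(2,5-dimethoxyphenyl)-5,8-dihydroxy-7-methoxy-4H-chromen-4-one
Conditions: Na2S2O4, EtOAc/H2O, rt, Ar
Reagents that add atoms: none
Why: Dithionite reduction of the p-quinone to the hydroquinone; the reductant is too mild to touch C2=C3 or C4=O, and the two-phase medium limits contact of the quinone with bisulfite.

Step 8
Reactants: 11 2-(2,5-dimethoxyphenyl)-5,8-dihydroxy-7-methoxy-4H-chromen-4-one
Product: 12 2-(2,5-dimethoxyphenyl)-5-hydroxy-7,8-dimethoxy-4H-chromen-4-one (5-hydroxy-7,8,2',5'-tetramethoxyflavone)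
Conditions: MeI (1.05 equiv), K2CO3 (1.1 equiv), acetone, rt, Ar
Reagents that add atoms: iodomethane, CI
Why: Williamson O-methylation; with about one equivalent of weak base only the free C8 phenol should be ionised, while the C5 hydroxyl is tied up in its hydrogen bond to C4=O and is a poor nucleophile, so mono-methylation at C8 is expected.

## Compound list

1 | 2,6-dimethoxy-1,4-benzoquinone | COC1=CC(=O)C=C(OC)C1=O | starting material
2 | 2,6-dimethoxybenzene-1,4-diol | COc1cc(O)cc(OC)c1O | intermediate
3 | O,O-difluoroboron chelate of ketone 4 (BF2 bridging the acetyl oxygen and the ortho phenolic oxygen; 2,2-difluoro-6-hydroxy-5,7-dimethoxy-4-methyl-1,3,2-benzodioxaborinine) | CC1=[O+][B-](F)(F)Oc2cc(OC)c(O)c(OC)c12 | intermediate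
4 | 1-(3,6-dihydroxy-2,4-dimethoxyphenyl)ethanone | CC(=O)c1c(O)cc(OC)c(O)c1OC | intermediate
5 | 1-[3,6-bis(benzyloxy)-2,4-dimethoxyphenyl]ethanone | CC(=O)c1c(OCc2ccccc2)cc(OC)c(OCc2ccccc2)c1OC | intermediate
6 | methyl 2,5-dimethoxybenzoate | COC(=O)c1cc(OC)ccc1OC | starting material
7 | 1-[3,6-bis(benzyloxy)-2,4-dimethoxyphenyl]-3-(2,5-dimethoxyphenyl)propane-1,3-dione | COc1ccc(OC)c(c1)C(=O)CC(=O)c1c(OCc2ccccc2)cc(OC)c(OCc2ccccc2)c1OC | intermediate
8 | 1-(3,6-dihydroxy-2,4-dimethoxyphenyl)-3-(2,5-dimethoxyphenyl)propane-1,3-dione | COc1ccc(OC)c(c1)C(=O)CC(=O)c1c(O)cc(OC)c(O)c1OC | intermediate
9 | 1-(2,4-dimethoxy-3,6-dioxocyclohexa-1,4-dien-1-yl)-3-(2,5-dimethoxyphenyl)propane-1,3-dione | COc1ccc(OC)c(c1)C(=O)CC(=O)C1=C(OC)C(=O)C(OC)=CC1=O | intermediate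
10 | 2-(2,5-dimethoxyphenyl)-7-methoxy-4H-chromene-4,5,8-trione | COc1ccc(OC)c(c1)C1=CC(=O)C2=C(O1)C(=O)C(OC)=CC2=O | intermediate
11 | 2-(2,5-dimethoxyphenyl)-5,8-dihydroxy-7-methoxy-4H-chromen-4-one | COc1ccc(OC)c(-c2cc(=O)c3c(O)cc(OC)c(O)c3o2)c1 | intermediate
12 | 2-(2,5-dimethoxyphenyl)-5-hydroxy-7,8-dimethoxy-4H-chromen-4-one | COc1ccc(OC)c(-c2cc(=O)c3c(O)cc(OC)c(OC)c3o2)c1 | target

## Step count and least certain steps

Total step count: 8. Longest linear sequence: 8 steps (1 to 12); ester 6 enters in step 4.

**Step 6 (key step).** The ring closure may be outrun by intermolecular conjugate addition at the unsubstituted C6 of the acylquinone, by the enol carbon of a second molecule or by liberated methanol. The electron-poor quinone may also decompose on the basic Ag2O surface, and the chelated enol may be slow to twist into the geometry that brings its oxygen over C8a. The fallback uses known chemistry, sets out from 2 and comes back to the route at 12. Compound 2 would be methylated twice (Me2SO4, K2CO3, acetone) to 1,2,3,5-tetramethoxybenzene F1. Friedel–Crafts acetylation of this arene with AcCl and AlCl3 is expected to give 1-(2-hydroxy-3,4,6-trimethoxyphenyl)ethanone F2, with loss of the crowded ortho methyl ether that is flanked by a second methoxy group. Claisen condensation of the hydroxyketone with ester 6 (LiN(SiMe3)2, THF) would give 1-(2,5-dimethoxyphenyl)-3-(2-hydroxy-3,4,6-trimethoxyphenyl)propane-1,3-dione F3. This diketone has a single free hydroxyl, so acid cyclodehydration (cat. H2SO4, AcOH, heat) can only give 2-(2,5-dimethoxyphenyl)-5,7,8-trimethoxy-4H-chromen-4-one F4. BCl3 in CH2Cl2 at low temperature should then cleave only the C5 methyl ether next to the carbonyl and give 12.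

**Step 8.** Over-methylation at the chelated C5 hydroxyl, or re-oxidation of the hydroquinone by traces of air under base before it is alkylated, would erode the selectivity. The fallback sets out from 11 and returns at 12. Both hydroxyls would be methylated with excess Me2SO4 and K2CO3 in refluxing acetone to 2-(2,5-dimethoxyphenyl)-5,7,8-trimethoxy-4H-chromen-4-one F5, which has the same structure as F4. The C5 methyl ether would then be removed by chelation-directed cleavage with BCl3 in CH2Cl2, so the selectivity rests on demethylation instead of methylation.

**Step 4.** Acylation may stall because the enolate of the di-ortho-substituted, electron-rich ketone and the ortho-methoxy benzoate are both sluggish, leaving room for retro-Claisen cleavage or ester hydrolysis on work-up. The fallback sets out from 5 and returns at 7. The lithium enolate of 5 (LiN(iPr)2, THF, −78 °C) would be added to 2,5-dimethoxybenzaldehyde to give racemic 1-[3,6-bis(benzyloxy)-2,4-dimethoxyphenyl]-3-(2,5-dimethoxyphenyl)-3-hydroxypropan-1-one F6. Oxidation of the secondary alcohol with Dess–Martin periodinane would give 7, replacing the acyl transfer by an aldol addition and an oxidation.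

**Step 5.** Over-reduction of the benzylic ketone or of the enol, slow cleavage of the benzyl ether flanked by two methoxy groups, or air oxidation during filtration could spoil the hydroquinone. The fallback sets out from 4 and returns at 8 without any protecting group. The trianion of 4, formed with LiN(SiMe3)2 (4 equiv) in THF, would be acylated on carbon by ester 6, and mild acidic work-up under argon would give 8 directly. Steps 3 to 5 then drop out and no new compound is made.

## Further compounds

F1 | step 6 | 1,2,3,5-tetramethoxybenzene | COc1cc(OC)c(OC)c(OC)c1
F2 | step 6 | 1-(2-hydroxy-3,4,6-trimethoxyphenyl)ethanone | CC(=O)c1c(O)c(OC)c(OC)cc1OC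
F3 | step 6 | 1-(2,5-dimethoxyphenyl)-3-(2-hydroxy-3,4,6-trimethoxyphenyl)propane-1,3-dione | COc1ccc(OC)c(c1)C(=O)CC(=O)c1c(O)c(OC)c(OC)cc1OC
F4 | step 6 | 2-(2,5-dimethoxyphenyl)-5,7,8-trimethoxy-4H-chromen-4-one | COc1ccc(OC)c(-c2cc(=O)c3c(OC)cc(OC)c(OC)c3o2)c1
F5 | step 8 | 2-(2,5-dimethoxyphenyl)-5,7,8-trimethoxy-4H-chromen-4-one | COc1ccc(OC)c(-c2cc(=O)c3c(OC)cc(OC)c(OC)c3o2)c1
F6 | step 4 | 1-[3,6-bis(benzyloxy)-2,4-dimethoxyphenyl]-3-(2,5-dimethoxyphenyl)-3-hydroxypropan-1-one (racemic) | COc1ccc(OC)c(c1)C(O)CC(=O)c1c(OCc2ccccc2)cc(OC)c(OCc2ccccc2)c1OC
F0 | step 5 | none | none
A1 | alternative 1 | 2-(hydroxymethyl)-3,5,6-trimethoxyphenol | OCc1c(OC)cc(OC)c(OC)c1O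
A2 | alternative 1 | 2-ethynyl-1,4-dimethoxybenzene | C#Cc1cc(OC)ccc1OC
A3 | alternative 1 | 2-(2,5-dimethoxyphenyl)-5,7,8-trimethoxy-4H-chromene | COc1ccc(OC)c(c1)C1=CCc2c(OC)cc(OC)c(OC)c2O1
A4 | alternative 2 | methyl 3-[6-(2,5-dimethoxyphenyl)-2-(methoxymethyl)-4-oxo-4H-pyran-3-yl]-3-oxopropanoate | COCC1=C(C(=O)CC(=O)OC)C(=O)C=C(O1)c1cc(OC)ccc1OC
A5 | alternative 2 | 2-(2,5-dimethoxyphenyl)-5,7-dihydroxy-8-methoxy-4H-chromen-4-one | COc1ccc(OC)c(-c2cc(=O)c3c(O)cc(O)c(OC)c3o2)c1
A6 | alternative 3 | 2,3,5-trimethoxyphenol | COc1cc(O)c(OC)c(OC)c1
A7 | alternative 3 | methyl 3-(2,5-dimethoxyphenyl)prop-2-ynoate | COC(=O)C#Cc1cc(OC)ccc1OC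
A8 | alternative 3 | (Z)-3-(2,5-dimethoxyphenyl)-3-(2,3,5-trimethoxyphenoxy)prop-2-enoic acid | OC(=O)/C=C(\Oc1cc(OC)cc(OC)c1OC)c1cc(OC)ccc1OC
A9 | alternative 3 | 2-(2,5-dimethoxyphenyl)-5,7,8-trimethoxy-4H-chromen-4-one | COc1ccc(OC)c(-c2cc(=O)c3c(OC)cc(OC)c(OC)c3o2)c1
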